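**Strategy**

Everything rests on cutting the two C3–C4 bonds of the C15 side chains at the quaternary benzylic C3 atoms, which are constitutionally identical but 3R on ring A (monophenol ring) and 3S on ring B (catechol ring). One twofold lithiation–borylation joins a heterochiral diaryl ether bis(N,N-diisopropylcarbamate), (R)-carbinol on ring A and (S)-carbinol on ring B, all three phenols as MOM ethers, to two molecules of homogeranyl pinacol boronate; stereospecific 1,2-migrations give both quaternary centres as tertiary boronates. The carbinols come from antipodal transfer hydrogenations ahead of an Ullmann ether coupling; twofold Zweifel vinylation and MOM removal complete the target.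

Key step: step 10

Assumption: (E)-geranyl bromide is bought and used as the C10 electrophile.

Remark: ring B is bought as an aldehyde, so its methyl ketone is made by methyl addition and oxidation before the asymmetric reduction. MOM is kept on all three phenols because it survives s-BuLi, the Ullmann base and the Zweifel reagents and leaves only in the final acid step. The two carbinol centres are set in separate flasks, so any minor enantiomer of 3 or 8 would end up as a diastereomer of 9; both should be brought to high enantiomeric purity (recrystallisation if required) before step 7.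

**Route**

Step 1
Reactants: 1 3',4'-dihydroxyacetophenone
Product: 2 1-[3-hydroxy-4-(methoxymethoxy)phenyl]ethan-1-one
Conditions: MOMCl (1.05 equiv), K2CO3 (1.1 equiv), acetone, 0 °C → rt
Reagents that add atoms: chloromethyl methyl ether (MOMCl), COCCl
Why: Williamson-type O-alkylation; the 4-OH, para to the acetyl group, is the more acidic phenol, so one equivalent of K2CO3 should ionise and protect it and leave the 3-OH free for the later ether coupling.

Step 2
Reactants: 2 1-[3-hydroxy-4-(methoxymethoxy)phenyl]ethan-1-one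
Product: 3 5-[(1R)-1-hydroxyethyl]-2-(methoxymethoxy)phenol
Conditions: RuCl[(R,R)-TsDPEN](p-cymene) (1 mol %), HCO2H–Et3N (5:2), EtOAc, 35 °C
Reagents that add atoms: none
Why: Asymmetric transfer hydrogenation of an aryl methyl ketone with a Ru–TsDPEN–arene catalyst; the (R,R)-ligand should deliver hydride to the Si face of the carbonyl and set the (R)-carbinol, and the phenol and the MOM acetal tolerate the buffered formate medium.

Step 3
Reactants: 4 3-bromo-4,5-dihydroxybenzaldehyde
Product: 5 3-bromo-4,5-bis(methoxymethoxy)benzaldehyde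
Conditions: MOMCl (2.6 equiv), K2CO3 (3 equiv), acetone, 0 → 50 °C, N2
Reagents that add atoms: chloromethyl methyl ether (MOMCl), COCCl
Why: Twofold Williamson-type MOM protection of the catechol; the aldehyde and the aryl bromide are inert to K2CO3 and MOMCl.

Step 4
Reactants: 5 3-bromo-4,5-bis(methoxymethoxy)benzaldehyde
Product: 6 rac-1-[3-bromo-4,5-bis(methoxymethoxy)phenyl]ethan-1-ol
Conditions: MeMgBr (1.2 equiv), THF, 0 °C; aq. NH4Cl
Reagents that add atoms: methylmagnesium bromide, C[Mg]Br
Why: Grignard addition to the aldehyde; the aryl bromide does not exchange with MeMgBr at 0 °C, and the racemic carbinol centre is erased in step 5.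

Step 5
Reactants: 6 rac-1-[3-bromo-4,5-bis(methoxymethoxy)phenyl]ethan-1-ol
Product: 7 1-[3-bromo-4,5-bis(methoxymethoxy)phenyl]ethan-1-one
Conditions: MnO2 (10 equiv), CH2Cl2, rt
Reagents that add atoms: none
Why: MnO2 oxidation of an electron-rich benzylic alcohol to the aryl methyl ketone under neutral conditions that leave the MOM ethers and the bromide alone.

Step 6
Reactants: 7 1-[3-bromo-4,5-bis(methoxymethoxy)phenyl]ethan-1-one
Product: 8 (1S)-1-[3-bromo-4,5-bis(methoxymethoxy)phenyl]ethan-1-ol
Conditions: RuCl[(S,S)-TsDPEN](p-cymene) (1 mol %), HCO2H–Et3N (5:2), EtOAc, 35 °C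
Reagents that add atoms: none
Why: Asymmetric transfer hydrogenation as in step 2 with the antipodal (S,S)-ligand, which should deliver hydride to the Re face and set the (S)-carbinol; the aryl bromide is not reduced by the ruthenium hydride.

Step 7
Reactants: 3 5-[(1R)-1-hydroxyethyl]-2-(methoxymethoxy)phenol (1.2 equiv); 8 (1S)-1-[3-bromo-4,5-bis(methoxymethoxy)phenyl]ethan-1-ol
Product: 9 (1R)-1-[3-{5-[(1S)-1-hydroxyethyl]-2,3-bis(methoxymethoxy)phenoxy}-4-(methoxymethoxy)phenyl]ethan-1-ol
Conditions: CuI (10 mol %), picolinic acid (20 mol %), K3PO4 (2 equiv), DMSO, 90 °C, Ar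
Reagents that add atoms: none
Why: Ullmann-type copper-catalysed C–O coupling; K3PO4 ionises only the phenol of 3, the picolinate–copper catalyst is suited to ortho-substituted partners, and the un-ionised secondary carbinols should be neither arylated nor epimerised, so both stereocentres pass through unchanged.

Step 8
Reactants: 9 diaryl ether diol
Product: 10 (1R)-1-[3-{5-[(1S)-1-(N,N-diisopropylcarbamoyloxy)ethyl]-2,3-bis(methoxymethoxy)phenoxy}-4-(methoxymethoxy)phenyl]ethyl N,N-diisopropylcarbamate
Conditions: i-Pr2NCOCl (3 equiv), Et3N (4 equiv), CH2Cl2, reflux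
Reagents that add atoms: N,N-diisopropylcarbamoyl chloride, CC(C)N(C(C)C)C(Cl)=O
Why: O-carbamoylation (acyl substitution at the carbamoyl chloride) of both secondary alcohols; no bond at either stereocentre is broken, so R on ring A and S on ring B are retained.

Step 9
Reactants: 11 (E)-geranyl bromide
Product: 12 2-[(3E)-4,8-dimethylnona-3,7-dien-1-yl]-4,4,5,5-tetramethyl-1,3,2-dioxaborolane (homogeranyl pinacol boronate)
Conditions: CH2(Bpin)2 (1.5 equiv), NaOt-Bu (1.5 equiv), THF, 0 °C → rt
Reagents that add atoms: bis(4,4,5,5-tetramethyl-1,3,2-dioxaborolan-2-yl)methane, CC1(C)OB(CB2OC(C)(C)C(C)(C)O2)OC1(C)C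
Why: Deborylative alkylation of a geminal bis(boronate); tert-butoxide adds to one boron of CH2(Bpin)2 and the resulting α-boryl carbanion displaces the primary allylic bromide by SN2, so the (E)-trisubstituted alkene is carried over unchanged.

Step 10
Reactants: 10 diaryl ether bis(N,N-diisopropylcarbamate); 12 homogeranyl pinacol boronate (3 equiv)
Product: 15 bis(tertiary pinacol boronate) carrying both C15 chains (C–B carbon R on ring A; S on ring B), via dilithiated bis(carbamate) 13 (not isolated), via dilithium bis(boronate) ate complex 14 (not isolated)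
Conditions: s-BuLi (2.5 equiv), Et2O, −78 °C, 1 h; 12, −78 °C, 2 h; MgBr2 in MeOH (1 M, 3 equiv), −78 °C → rt
Reagents that add atoms: none
Why: s-BuLi, guided by the carbamate carbonyl, removes each benzylic hydrogen with retention to give the twofold α-oxybenzyllithium 13, which is configurationally stable at −78 °C in Et2O; each C–Li bond captures 12 at boron with retention (14), and on warming with MgBr2/MeOH the homogeranyl CH2 shifts from boron to carbon anti to the leaving carbamate, with inversion, forming both C3–C4 bonds. The closest known reaction is the lithiation–borylation of enantioenriched secondary benzylic carbamates with pinacol boronic esters to give tertiary boronic esters. No ring is closed. Each new quaternary centre is controlled only by the carbinol configuration of its own arm (retention, retention, inversion), so the (R)-carbinol on ring A gives the (R)-C–B centre and the (S)-carbinol on ring B gives the (S)-C–B centre, the ether oxygen insulating the two sites from each other. The step needs benzylic deprotonation to outrun ring lithiation beside the MOM ethers, which the coordinating carbamate, the acidity of the benzylic α-oxy C–H, amine-free Et2O at −78 °C and a near-stoichiometric charge of base should secure; it also needs ate-complex formation on these electron-rich rings not to revert, which MgBr2/MeOH secures by speeding the migration and protonating any released carbanion.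

Step 11
Reactants: 15 bis(tertiary pinacol boronate)
Product: 18 tris(MOM) ether of the target (bis-vinyl compound; 3R on ring A; 3S on ring B), via dilithium bis(vinylboronate) ate complex 16 (not isolated), via bis(β-iodoalkyl boronate) 17 (not isolated)
Conditions: CH2=CHLi (8 equiv, from Sn(CH=CH2)4 and n-BuLi), THF, −78 °C; I2 (8 equiv), MeOH, −78 °C; NaOMe (16 equiv), MeOH, −78 °C → rt; aq. Na2S2O3
Reagents that add atoms: vinyllithium, [Li]C=C, made in the flask from tetravinylstannane, C=C[Sn](C=C)(C=C)C=C
Why: Zweifel olefination; vinyllithium is small enough to add to the hindered tertiary boronates (16), iodine triggers a 1,2-shift of each benzylic carbon from boron to the vinyl carbon with retention (17), methoxide induces anti elimination of boron and iodide, and at −78 °C iodine should react at the electron-rich alkenylboronate far faster than at the trisubstituted alkenes or the arenes.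

Step 12
Reactants: 18 tris(MOM) ether of the target
Product: 19 3-{2-hydroxy-5-[(3R,6E)-3,7,11-trimethyldodeca-1,6,10-trien-3-yl]phenoxy}-5-[(3S,6E)-3,7,11-trimethyldodeca-1,6,10-trien-3-yl]benzene-1,2-diol (CNP0296687.1)
Conditions: 3 M aq. HCl, MeOH–THF (degassed), 40 °C, Ar
Reagents that add atoms: none
Why: Acid-catalysed acetal exchange transfers the three phenolic MOM groups to methanol; dilute acid at 40 °C should not protonate the trisubstituted alkenes, no phenol sits ortho to an allyl-type chain so no chroman can form, and the quaternary centres carry no ionisable bond.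

**Compound list**

1 | 3',4'-dihydroxyacetophenone | CC(=O)c1ccc(O)c(O)c1 | starting material
2 | 1-[3-hydroxy-4-(methoxymethoxy)phenyl]ethan-1-one | CC(=O)c1ccc(OCOC)c(O)c1 | intermediate
3 | 5-[(1R)-1-hydroxyethyl]-2-(methoxymethoxy)phenol | C[C@@H](O)c1ccc(OCOC)c(O)c1 | intermediate
4 | 3-bromo-4,5-dihydroxybenzaldehyde | O=Cc1cc(O)c(O)c(Br)c1 | starting material
5 | 3-bromo-4,5-bis(methoxymethoxy)benzaldehyde | O=Cc1cc(OCOC)c(OCOC)c(Br)c1 | intermediate
6 | rac-1-[3-bromo-4,5-bis(methoxymethoxy)phenyl]ethan-1-ol | CC(O)c1cc(OCOC)c(OCOC)c(Br)c1 | intermediate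
7 | 1-[3-bromo-4,5-bis(methoxymethoxy)phenyl]ethan-1-one | CC(=O)c1cc(OCOC)c(OCOC)c(Br)c1 | intermediate
8 | (1S)-1-[3-bromo-4,5-bis(methoxymethoxy)phenyl]ethan-1-ol | C[C@H](O)c1cc(OCOC)c(OCOC)c(Br)c1 | intermediate
9 | (1R)-1-[3-{5-[(1S)-1-hydroxyethyl]-2,3-bis(methoxymethoxy)phenoxy}-4-(methoxymethoxy)phenyl]ethan-1-ol | C[C@@H](O)c1ccc(OCOC)c(Oc2cc([C@H](C)O)cc(OCOC)c2OCOC)c1 | intermediate
10 | bis(N,N-diisopropylcarbamate) of 9, carbinol carbon R on ring A and S on ring B | C[C@@H](OC(=O)N(C(C)C)C(C)C)c1ccc(OCOC)c(Oc2cc([C@H](C)OC(=O)N(C(C)C)C(C)C)cc(OCOC)c2OCOC)c1 | intermediate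
11 | (E)-geranyl bromide, (2E)-1-bromo-3,7-dimethylocta-2,6-diene | CC(C)=CCC/C(C)=C/CBr | starting material
12 | homogeranyl pinacol boronate, 2-[(3E)-4,8-dimethylnona-3,7-dien-1-yl]-4,4,5,5-tetramethyl-1,3,2-dioxaborolane | CC(C)=CCC/C(C)=C/CCB1OC(C)(C)C(C)(C)O1 | intermediate
13 | dilithiated bis(carbamate): 10 with each benzylic H replaced by Li with retention (R on ring A, S on ring B) | C[C@@]([Li])(OC(=O)N(C(C)C)C(C)C)c1ccc(OCOC)c(Oc2cc([C@]([Li])(C)OC(=O)N(C(C)C)C(C)C)cc(OCOC)c2OCOC)c1 | intermediate
14 | dilithium bis(boronate) ate complex: each benzylic carbon of 10 bound to a tetracoordinate pinacol borate that carries the homogeranyl group, carbamates still in place (R on ring A, S on ring B) | C[C@@]([B-]1(CC/C=C(\C)CCC=C(C)C)OC(C)(C)C(C)(C)O1)(OC(=O)N(C(C)C)C(C)C)c1ccc(OCOC)c(Oc2cc([C@]([B-]3(CC/C=C(\C)CCC=C(C)C)OC(C)(C)C(C)(C)O3)(C)OC(=O)N(C(C)C)C(C)C)cc(OCOC)c2OCOC)c1.[Li+].[Li+] | intermediate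
15 | bis(tertiary pinacol boronate): each benzylic carbon bears CH3, Bpin, aryl and the (E)-4,8-dimethylnona-3,7-dienyl chain; C–B carbon R on ring A, S on ring B | CC1(C)OB(OC1(C)C)[C@@](C)(CC/C=C(\C)CCC=C(C)C)c1ccc(OCOC)c(Oc2cc([C@](C)(B3OC(C)(C)C(C)(C)O3)CC/C=C(\C)CCC=C(C)C)cc(OCOC)c2OCOC)c1 | intermediate
16 | dilithium bis(vinylboronate) ate complex: 15 with a vinyl group added to each boron | C=C[B-]1(OC(C)(C)C(C)(C)O1)[C@@](C)(CC/C=C(\C)CCC=C(C)C)c1ccc(OCOC)c(Oc2cc([C@](C)([B-]3(C=C)OC(C)(C)C(C)(C)O3)CC/C=C(\C)CCC=C(C)C)cc(OCOC)c2OCOC)c1.[Li+].[Li+] | intermediate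
17 | bis(β-iodoalkyl boronate): each quaternary carbon bears CH(Bpin)CH2I in place of Bpin (the CH(Bpin) centres are uncontrolled and vanish on elimination) | ICC(B1OC(C)(C)C(C)(C)O1)[C@@](C)(CC/C=C(\C)CCC=C(C)C)c1ccc(OCOC)c(Oc2cc([C@](C)(C(CI)B3OC(C)(C)C(C)(C)O3)CC/C=C(\C)CCC=C(C)C)cc(OCOC)c2OCOC)c1 | intermediate
18 | tris(MOM) ether of the target: both quaternary carbons bear vinyl; 3R on ring A, 3S on ring B | C=C[C@@](C)(CC/C=C(\C)CCC=C(C)C)c1ccc(OCOC)c(Oc2cc([C@](C)(C=C)CC/C=C(\C)CCC=C(C)C)cc(OCOC)c2OCOC)c1 | intermediate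
19 | 3-{2-hydroxy-5-[(3R,6E)-3,7,11-trimethyldodeca-1,6,10-trien-3-yl]phenoxy}-5-[(3S,6E)-3,7,11-trimethyldodeca-1,6,10-trien-3-yl]benzene-1,2-diol | C=C[C@@](C)(CC/C=C(\C)CCC=C(C)C)c1ccc(O)c(Oc2cc([C@](C)(C=C)CC/C=C(\C)CCC=C(C)C)cc(O)c2O)c1 | target

**Step count and risks**

Total step count: 12. Longest linear sequence: 9 steps (steps 3, 4, 5, 6, 7, 8, 10, 11, 12, from 4).

The three steps most likely to fail:

1. Step 10. The twofold metalation or boronate capture may stop after one arm, ring deprotonation next to an acetal oxygen may compete once the first benzylic anion is in place, or configuration may leak through reversible ate-complex formation. The fallback builds one arm at a time, so that only one carbanion is present in each operation; it sets out from 8 (with 3 and 12) and comes back to the route at 18. Alcohol 8 is carbamoylated (i-Pr2NCOCl, Et3N, CH2Cl2, reflux) to the ring B bromo carbamate F1, which is joined to phenol 3 under the conditions of step 7 to give the diaryl ether mono-carbamate F2, whose ring A carbinol is free. s-BuLi (2.3 equiv, the first equivalent only forming the lithium alkoxide), then 12, then MgBr2/MeOH give the ring B tertiary boronate F3, and Zweifel olefination as in step 11 gives the ring B vinyl carbinol F4. Carbamoylation of the ring A carbinol gives the ring A carbamate F5, a second single-site lithiation–borylation with 12 gives the ring A tertiary boronate F6, and Zweifel olefination of F6 gives 18.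

2. Step 7. Oxidative addition of the electron-rich, ortho-oxygenated aryl bromide to copper may be too slow, so that the coupling stalls or the bromide is reduced. The fallback reverses the role of ring B from halide to boron partner; it sets out from 8 and comes back at 9. Miyaura borylation of 8 (B2pin2, PdCl2(dppf), KOAc, dioxane, 85 °C) gives the ring B aryl pinacol boronate F7, and Chan–Lam coupling of F7 with phenol 3 (Cu(OAc)2, B(OH)3, 4 Å MS, MeCN, 80 °C, air) gives 9.

3. Step 11. Ate-complex formation at the two hindered tertiary boronates may be incomplete, or iodine may attack the trisubstituted alkenes or the oxygenated rings. The fallback avoids iodine and builds the vinyl groups by homologation and carbonyl olefination; it sets out from 15 and comes back at 18. Matteson homologation of both C–B bonds (BrCH2Cl, n-BuLi, THF, −78 °C → rt, 1,2-shift with retention) gives the bis(primary boronate) F8, NaOH/H2O2 oxidation gives the diol F9, Dess–Martin periodinane (NaHCO3, CH2Cl2) gives the dialdehyde F10, whose α-carbons are quaternary and cannot epimerise, and Wittig methylenation (Ph3PCH3Br, KOt-Bu, THF, 0 °C) gives 18.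

**Further compounds**

F1 | step 10 | (1S)-1-[3-bromo-4,5-bis(methoxymethoxy)phenyl]ethyl N,N-diisopropylcarbamate | C[C@H](OC(=O)N(C(C)C)C(C)C)c1cc(OCOC)c(OCOC)c(Br)c1
F2 | step 10 | (1S)-1-[3-{5-[(1R)-1-hydroxyethyl]-2-(methoxymethoxy)phenoxy}-4,5-bis(methoxymethoxy)phenyl]ethyl N,N-diisopropylcarbamate | C[C@@H](O)c1ccc(OCOC)c(Oc2cc([C@H](C)OC(=O)N(C(C)C)C(C)C)cc(OCOC)c2OCOC)c1
F3 | step 10 | ring B tertiary pinacol boronate (C–B carbon S, homogeranyl chain attached) with free (R)-carbinol on ring A | C[C@@H](O)c1ccc(OCOC)c(Oc2cc([C@](C)(B3OC(C)(C)C(C)(C)O3)CC/C=C(\C)CCC=C(C)C)cc(OCOC)c2OCOC)c1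
F4 | step 10 | ring B vinyl quaternary compound (3S) with free (R)-carbinol on ring A | C[C@@H](O)c1ccc(OCOC)c(Oc2cc([C@](C)(C=C)CC/C=C(\C)CCC=C(C)C)cc(OCOC)c2OCOC)c1
F5 | step 10 | N,N-diisopropylcarbamate of F4 at the ring A (R)-carbinol | C[C@@H](OC(=O)N(C(C)C)C(C)C)c1ccc(OCOC)c(Oc2cc([C@](C)(C=C)CC/C=C(\C)CCC=C(C)C)cc(OCOC)c2OCOC)c1
F6 | step 10 | ring A tertiary pinacol boronate (C–B carbon R) with the ring B vinyl quaternary centre (3S) in place | CC1(C)OB(OC1(C)C)[C@@](C)(CC/C=C(\C)CCC=C(C)C)c1ccc(OCOC)c(Oc2cc([C@](C)(C=C)CC/C=C(\C)CCC=C(C)C)cc(OCOC)c2OCOC)c1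
F7 | step 7 | (1S)-1-[3,4-bis(methoxymethoxy)-5-(4,4,5,5-tetramethyl-1,3,2-dioxaborolan-2-yl)phenyl]ethan-1-ol | C[C@H](O)c1cc(OCOC)c(OCOC)c(B2OC(C)(C)C(C)(C)O2)c1
F8 | step 11 | bis(primary pinacol boronate): 15 with a CH2 inserted into each C–B bond, spatial arrangement at both quaternary carbons retained | CC1(C)OB(OC1(C)C)C[C@@](C)(CC/C=C(\C)CCC=C(C)C)c1ccc(OCOC)c(Oc2cc([C@](C)(CB3OC(C)(C)C(C)(C)O3)CC/C=C(\C)CCC=C(C)C)cc(OCOC)c2OCOC)c1
F9 | step 11 | diol: each quaternary carbon bears CH2OH in place of CH2Bpin | OC[C@@](C)(CC/C=C(\C)CCC=C(C)C)c1ccc(OCOC)c(Oc2cc([C@](C)(CO)CC/C=C(\C)CCC=C(C)C)cc(OCOC)c2OCOC)c1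
F10 | step 11 | dialdehyde: each quaternary carbon bears CHO | O=C[C@@](C)(CC/C=C(\C)CCC=C(C)C)c1ccc(OCOC)c(Oc2cc([C@](C)(C=O)CC/C=C(\C)CCC=C(C)C)cc(OCOC)c2OCOC)c1
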